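**Retrosynthetic overview**
1. Target ⇐ O-desilylation ⇐ Evans–Tishchenko reduction (CH3CHO) of a macrocyclic 11-hydroxy-9-ketone, which sets C9 and puts the acetate on O11 in one step.
2. 14-membered carbocycle (last ring formed) ⇐ Nozaki–Hiyama–Kishi closure of C8–C9 from a (Z)-alkenyl iodide and a C9 aldehyde.
3. α-Methylene-ε-lactone (formed before the macrocycle) ⇐ epoxy-acid lactonization: the C16 acid opens an (11R,12R)-epoxide at C12 with inversion; the acrylic acid comes from a malonate (CH2O, −CO2).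
4. C3–C4 bond and the C3 stereocentre ⇐ new chromium-catalysed asymmetric alkenylation of a C3 aldehyde by an alkenylzirconocene made from a skipped iodo-enyne.
5. C3 aldehyde ⇐ organocatalytic malonate Michael addition (C1), cross-metathesis, Shi epoxidation (first ring, C11/C12), carboalumination/oxirane opening of hex-1-en-5-yne; enyne ⇐ but-2-yn-1-ol.

Assumption: cembrane numbering is used (C1 carries C15(=C17H2)–C16; methyls C18, C19, C20 sit on C4, C8, C12), and the (R)-sulfonamide–oxazoline ligand of step 9 is taken as the enantiomer that directs Re-face alkenylation.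

**Route**

Step 1
Reactants: 1 hex-1-en-5-yne
Product: 4 (E)-4-methylocta-3,7-dien-1-ol, via alkenyldimethylalane 2 (not isolated), via lithium alkenylalanate 3 (not isolated)
Conditions: AlMe3 (2 equiv), Cp2ZrCl2 (0.25 equiv), CH2Cl2, 0 to 23 °C; then n-BuLi, hexane/THF, −30 °C; oxirane (3 equiv), −30 to 23 °C; 1 M HCl
Reagents that add atoms: trimethylaluminium C[Al](C)C; oxirane C1CO1
Why: Negishi zirconium-catalysed carboalumination adds CH3 and Al syn across the alkyne only (Al on the terminal carbon), and the derived alanate opens oxirane with retention, fixing the E C11=C12 olefin with the C20 methyl.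

Step 2
Reactants: 4 (E)-4-methylocta-3,7-dien-1-ol
Product: 5 (E)-tert-butyl(dimethyl)[(4-methylocta-3,7-dien-1-yl)oxy]silane
Conditions: TBSCl, imidazole, DMF, 23 °C
Reagents that add atoms: tert-butyl(chloro)dimethylsilane CC(C)(C)[Si](C)(C)Cl
Why: Standard silylation of the primary alcohol, so that O9 cannot open the later epoxide.

Step 3
Reactants: 5 (E)-tert-butyl(dimethyl)[(4-methylocta-3,7-dien-1-yl)oxy]silane
Product: 6 (2R,3R)-3-(but-3-en-1-yl)-2-{2-[(tert-butyldimethylsilyl)oxy]ethyl}-3-methyloxirane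
Conditions: D-fructose-derived Shi ketone (0.3 equiv), KHSO5 (as 2KHSO5·KHSO4·K2SO4, 1.4 equiv), K2CO3, Bu4NHSO4 (cat.), MeCN/CH2(OMe)2/aq. Na2B4O7, 0 °C
Reagents that add atoms: potassium peroxymonosulfate [K+].[O-]S(=O)(=O)OO
Why: Shi asymmetric epoxidation: the chiral dioxirane attacks only the electron-rich trisubstituted E olefin (the monosubstituted alkene is inert) through the spiro transition state and sets the (11R,12R) epoxide by catalyst control.

Step 4
Reactants: 6 (2R,3R)-3-(but-3-en-1-yl)-2-{2-[(tert-butyldimethylsilyl)oxy]ethyl}-3-methyloxirane; 7 (E)-but-2-enal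
Product: 8 (E)-5-[(2R,3R)-3-{2-[(tert-butyldimethylsilyl)oxy]ethyl}-2-methyloxiran-2-yl]pent-2-enal
Conditions: 7 (5 equiv), second-generation Grubbs catalyst RuCl2(=CHPh)(PCy3)(H2IMes) (5 mol %), CH2Cl2, 40 °C
Reagents that add atoms: none
Why: Olefin cross-metathesis of the terminal alkene with crotonaldehyde gives the E enal (C1=C2–C3HO); the trisubstituted epoxide is inert to the ruthenium carbene.

Step 5
Reactants: 8 (E)-5-[(2R,3R)-3-{2-[(tert-butyldimethylsilyl)oxy]ethyl}-2-methyloxiran-2-yl]pent-2-enal; 9 dimethyl malonate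
Product: 10 dimethyl 2-[(3S)-1-[(2R,3R)-3-{2-[(tert-butyldimethylsilyl)oxy]ethyl}-2-methyloxiran-2-yl]-5-oxopentan-3-yl]malonate
Conditions: 9 (1.5 equiv), (R)-α,α-bis[3,5-bis(trifluoromethyl)phenyl]prolinol trimethylsilyl ether (10 mol %), EtOH, 0 °C
Reagents that add atoms: none
Why: Iminium-catalysed (Jørgensen–Hayashi) Michael addition: the (R)-catalyst shields one face of the E iminium ion so that malonate adds to C1 from the other face, setting C1 as (S).

Step 6
Reactants: 11 but-2-yn-1-ol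
Product: 13 (Z)-3-iodobut-2-en-1-ol, via cyclic alkenylaluminate 12 (not isolated)
Conditions: NaAlH2(OCH2CH2OMe)2 (1.5 equiv), THF, 0 to 23 °C; EtOAc; then I2, −78 °C; aq. Na2S2O3
Reagents that add atoms: iodine II
Why: Hydroxyl-directed trans-hydroalumination puts Al on the distal alkyne carbon cis to CH2O, and iodinolysis with retention gives the Z alkenyl iodide that carries the C7=C8 geometry of the target.

Step 7
Reactants: 13 (Z)-3-iodobut-2-en-1-ol
Product: 14 (Z)-1-bromo-3-iodobut-2-ene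
Conditions: PBr3 (0.4 equiv), Et2O, 0 °C
Reagents that add atoms: phosphorus tribromide BrP(Br)Br
Why: SN2 conversion of the primary allylic alcohol into the bromide without touching the alkenyl iodide or the olefin geometry.

Step 8
Reactants: 14 (Z)-1-bromo-3-iodobut-2-ene
Product: 15 (Z)-6-iodohept-5-en-2-yne
Conditions: prop-1-ynylmagnesium bromide (1.3 equiv), CuBr·SMe2 (5 mol %), THF, −20 to 0 °C
Reagents that add atoms: prop-1-ynylmagnesium bromide CC#C[Mg]Br
Why: Copper-catalysed SN2 coupling of the alkynyl Grignard reagent with the primary allylic bromide gives the skipped enyne (C18, C4–C8, C19); the alkenyl C–I bond is inert here.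

Step 9
Reactants: 10 dimethyl 2-[(3S)-1-[(2R,3R)-3-{2-[(tert-butyldimethylsilyl)oxy]ethyl}-2-methyloxiran-2-yl]-5-oxopentan-3-yl]malonate; 15 (Z)-6-iodohept-5-en-2-yne
Product: 17 dimethyl 2-[(3S,5S,6E,9Z)-1-[(2R,3R)-3-{2-[(tert-butyldimethylsilyl)oxy]ethyl}-2-methyloxiran-2-yl]-5-hydroxy-10-iodo-6-methylundeca-6,9-dien-3-yl]malonate, via alkenylzirconocene chloride 16 (not isolated)
Conditions: 15 (1.5 equiv), Cp2Zr(H)Cl (1.6 equiv), CH2Cl2, 23 °C; then 10, CrCl3(THF)3 (10 mol %), (R)-N-[2-(4-isopropyl-4,5-dihydrooxazol-2-yl)-6-methylphenyl]methanesulfonamide (12 mol %), Et3N (12 mol %), THF/MeCN, 0 °C; aq. NaHCO3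
Reagents that add atoms: none
Why: Proposed new method: a redox-neutral, chromium-catalysed enantioselective aldehyde alkenylation in which syn hydrozirconation (Zr settling on the methyl-bearing alkyne carbon, about 9:1 or better after equilibration) gives 16, its alkenyl group passes from zirconium to the chiral sulfonamide complex of trivalent chromium (transfer to a more electronegative metal, as in the known Zr-to-Zn and Zr-to-Ni transmetalations), the alkenylchromium adds to the Re face of the aldehyde to form C3–C4 with retention of the E olefin and set C3 as (S), and the oxophilic zirconocene takes the alkoxide from chromium so the catalyst turns over without a reductant; because no zerovalent nickel or divalent chromium is present, the alkenyl iodide, the epoxide and the acidic malonate C–H are left alone; closest known reaction types are the catalytic asymmetric Nozaki–Hiyama–Kishi alkenylation and the hydrozirconation/Zr-to-Zn transmetalation/asymmetric aldehyde alkenylation.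

Step 10
Reactants: 17 dimethyl 2-[(3S,5S,6E,9Z)-1-[(2R,3R)-3-{2-[(tert-butyldimethylsilyl)oxy]ethyl}-2-methyloxiran-2-yl]-5-hydroxy-10-iodo-6-methylundeca-6,9-dien-3-yl]malonate
Product: 18 dimethyl 2-[(3S,5S,6E,9Z)-5-[(tert-butyldimethylsilyl)oxy]-1-[(2R,3R)-3-{2-[(tert-butyldimethylsilyl)oxy]ethyl}-2-methyloxiran-2-yl]-10-iodo-6-methylundeca-6,9-dien-3-yl]malonate
Conditions: TBSCl, imidazole, DMAP (cat.), DMF, 23 °C
Reagents that add atoms: tert-butyl(chloro)dimethylsilane CC(C)(C)[Si](C)(C)Cl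
Why: Silylation of the secondary allylic alcohol, done at once so that O3 can neither lactonize onto the malonate nor compete in step 13.

Step 11
Reactants: 18 dimethyl 2-[(3S,5S,6E,9Z)-5-[(tert-butyldimethylsilyl)oxy]-1-[(2R,3R)-3-{2-[(tert-butyldimethylsilyl)oxy]ethyl}-2-methyloxiran-2-yl]-10-iodo-6-methylundeca-6,9-dien-3-yl]malonate
Product: 19 2-[(3S,5S,6E,9Z)-5-[(tert-butyldimethylsilyl)oxy]-1-[(2R,3R)-3-{2-[(tert-butyldimethylsilyl)oxy]ethyl}-2-methyloxiran-2-yl]-10-iodo-6-methylundeca-6,9-dien-3-yl]malonic acid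
Conditions: LiOH (6 equiv), THF/MeOH/H2O, 23 °C; then 0.5 M HCl to pH 4, 0 °C
Reagents that add atoms: lithium hydroxide [Li+].[OH-]
Why: Ester saponification to the malonic acid; silyl ethers, the trisubstituted epoxide and the alkenyl iodide are stable to LiOH.

Step 12
Reactants: 19 2-[(3S,5S,6E,9Z)-5-[(tert-butyldimethylsilyl)oxy]-1-[(2R,3R)-3-{2-[(tert-butyldimethylsilyl)oxy]ethyl}-2-methyloxiran-2-yl]-10-iodo-6-methylundeca-6,9-dien-3-yl]malonic acid
Product: 20 2-[(3S,5S,6E,9Z)-5-[(tert-butyldimethylsilyl)oxy]-1-[(2R,3R)-3-{2-[(tert-butyldimethylsilyl)oxy]ethyl}-2-methyloxiran-2-yl]-10-iodo-6-methylundeca-6,9-dien-3-yl]prop-2-enoic acid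
Conditions: (CH2O)n (5 equiv), Et2NH (2 equiv), THF, 60 °C
Reagents that add atoms: formaldehyde C=O
Why: Mannich-type decarboxylative methylenation of the malonic acid gives the α-substituted acrylic acid (C15=C17 and C16) under mildly basic conditions that leave the epoxide intact.

Step 13
Reactants: 20 2-[(3S,5S,6E,9Z)-5-[(tert-butyldimethylsilyl)oxy]-1-[(2R,3R)-3-{2-[(tert-butyldimethylsilyl)oxy]ethyl}-2-methyloxiran-2-yl]-10-iodo-6-methylundeca-6,9-dien-3-yl]prop-2-enoic acid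
Product: 21 (4S,7S)-7-[(1R)-3-[(tert-butyldimethylsilyl)oxy]-1-hydroxypropyl]-4-[(2S,3E,6Z)-2-[(tert-butyldimethylsilyl)oxy]-7-iodo-3-methylocta-3,6-dien-1-yl]-7-methyl-3-methylideneoxepan-2-one
Conditions: (+)-camphor-10-sulfonic acid (10 mol %), CH2Cl2, 0 °C
Reagents that add atoms: none
Why: Acid-catalysed epoxy-acid lactonization (7-exo-tet intramolecular epoxide opening): the C16 carboxylic acid attacks the tertiary C12 from the back side, inverting it to (12S) and leaving the C11–O bond (11R) untouched, which closes the ε-lactone.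

Step 14
Reactants: 21 (4S,7S)-7-[(1R)-3-[(tert-butyldimethylsilyl)oxy]-1-hydroxypropyl]-4-[(2S,3E,6Z)-2-[(tert-butyldimethylsilyl)oxy]-7-iodo-3-methylocta-3,6-dien-1-yl]-7-methyl-3-methylideneoxepan-2-one
Product: 22 (4S,7S)-4-[(2S,3E,6Z)-2-[(tert-butyldimethylsilyl)oxy]-7-iodo-3-methylocta-3,6-dien-1-yl]-7-[(1R)-1,3-dihydroxypropyl]-7-methyl-3-methylideneoxepan-2-one
Conditions: HF·pyridine, pyridine, THF, 0 °C
Reagents that add atoms: none
Why: Selective cleavage of the primary silyl ether in the presence of the more hindered secondary allylic one under buffered HF·pyridine.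

Step 15
Reactants: 22 (4S,7S)-4-[(2S,3E,6Z)-2-[(tert-butyldimethylsilyl)oxy]-7-iodo-3-methylocta-3,6-dien-1-yl]-7-[(1R)-1,3-dihydroxypropyl]-7-methyl-3-methylideneoxepan-2-one
Product: 23 (4S,7S)-4-[(2S,3E,6Z)-2-[(tert-butyldimethylsilyl)oxy]-7-iodo-3-methylocta-3,6-dien-1-yl]-7-[(1R)-1-hydroxy-3-oxopropyl]-7-methyl-3-methylideneoxepan-2-one
Conditions: TEMPO (20 mol %), PhI(OAc)2 (1.2 equiv), CH2Cl2, 23 °C
Reagents that add atoms: none
Why: Oxoammonium (TEMPO/PhI(OAc)2) oxidation is selective for the primary C9 alcohol over the hindered secondary C11 alcohol and stops at the aldehyde.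

Step 16
Reactants: 23 (4S,7S)-4-[(2S,3E,6Z)-2-[(tert-butyldimethylsilyl)oxy]-7-iodo-3-methylocta-3,6-dien-1-yl]-7-[(1R)-1-hydroxy-3-oxopropyl]-7-methyl-3-methylideneoxepan-2-one
Product: 24 (1S,3S,4E,7Z,9RS,11R,12S)-3-[(tert-butyldimethylsilyl)oxy]-9,11-dihydroxycembra-4,7,15(17)-trien-16,12-olide
Conditions: CrCl2 (15 equiv), NiCl2 (0.15 equiv), DMSO, 23 °C, 2 mM, slow addition
Reagents that add atoms: none
Why: Intramolecular Nozaki–Hiyama–Kishi reaction: zerovalent nickel inserts into the alkenyl C–I bond with retention of the Z geometry, transmetalation gives the alkenylchromium, and its addition to the aldehyde at high dilution closes the 14-membered ring (the C9 configuration is erased in step 17).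

Step 17
Reactants: 24 (1S,3S,4E,7Z,9RS,11R,12S)-3-[(tert-butyldimethylsilyl)oxy]-9,11-dihydroxycembra-4,7,15(17)-trien-16,12-olide
Product: 25 (1S,3S,4E,7Z,11R,12S)-3-[(tert-butyldimethylsilyl)oxy]-11-hydroxy-9-oxocembra-4,7,15(17)-trien-16,12-olide
Conditions: MnO2 (30 equiv), CH2Cl2, 23 °C
Reagents that add atoms: none
Why: MnO2 oxidises only the allylic C9 alcohol and leaves the non-allylic C11 alcohol, giving the β-hydroxy enone.

Step 18
Reactants: 25 (1S,3S,4E,7Z,11R,12S)-3-[(tert-butyldimethylsilyl)oxy]-11-hydroxy-9-oxocembra-4,7,15(17)-trien-16,12-olide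
Product: 26 (1S,3S,4E,7Z,9R,11R,12S)-11-acetoxy-3-[(tert-butyldimethylsilyl)oxy]-9-hydroxycembra-4,7,15(17)-trien-16,12-olide
Conditions: SmI2 (0.3 equiv, premixed with the aldehyde), CH3CHO (10 equiv), THF, −10 °C
Reagents that add atoms: acetaldehyde CC=O
Why: Evans–Tishchenko reduction: the C11 hydroxyl forms a samarium-bound hemiacetal with acetaldehyde that delivers hydride intramolecularly to the C9 ketone through a chair transition state, giving the 1,3-anti (9R) alcohol and leaving the acetate on O11 only.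

Step 19
Reactants: 26 (1S,3S,4E,7Z,9R,11R,12S)-11-acetoxy-3-[(tert-butyldimethylsilyl)oxy]-9-hydroxycembra-4,7,15(17)-trien-16,12-olide
Product: 27 (1S,3S,4E,7Z,9R,11R,12S)-11-acetoxy-3,9-dihydroxycembra-4,7,15(17)-trien-16,12-olide
Conditions: HF·pyridine, THF/pyridine, 0 to 23 °C
Reagents that add atoms: none
Why: Fluoride cleavage of the last silyl ether; the α-methylene lactone, the acetate and the allylic alcohols tolerate buffered HF·pyridine.

**Compound list**

1 | hex-1-en-5-yne | C#CCCC=C | starting material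
2 | (E)-dimethyl(2-methylhexa-1,5-dien-1-yl)alane | C[Al](C)/C=C(\C)CCC=C | intermediate
3 | lithium (E)-butyl(dimethyl)(2-methylhexa-1,5-dien-1-yl)alanate | [Li+].CCCC[Al-](C)(C)/C=C(\C)CCC=C | intermediate
4 | (E)-4-methylocta-3,7-dien-1-ol | OCC/C=C(\C)CCC=C | intermediate
5 | (E)-tert-butyl(dimethyl)[(4-methylocta-3,7-dien-1-yl)oxy]silane | CC(C)(C)[Si](C)(C)OCC/C=C(\C)CCC=C | intermediate
6 | (2R,3R)-3-(but-3-en-1-yl)-2-{2-[(tert-butyldimethylsilyl)oxy]ethyl}-3-methyloxirane | CC(C)(C)[Si](C)(C)OCC[C@H]1O[C@]1(C)CCC=C | intermediate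
7 | (E)-but-2-enal (crotonaldehyde) | C/C=C/C=O | starting material
8 | (E)-5-[(2R,3R)-3-{2-[(tert-butyldimethylsilyl)oxy]ethyl}-2-methyloxiran-2-yl]pent-2-enal | CC(C)(C)[Si](C)(C)OCC[C@H]1O[C@]1(C)CC/C=C/C=O | intermediate
9 | dimethyl malonate | COC(=O)CC(=O)OC | starting material
10 | dimethyl 2-[(3S)-1-[(2R,3R)-3-{2-[(tert-butyldimethylsilyl)oxy]ethyl}-2-methyloxiran-2-yl]-5-oxopentan-3-yl]malonate | CC(C)(C)[Si](C)(C)OCC[C@H]1O[C@]1(C)CC[C@H](C(C(=O)OC)C(=O)OC)CC=O | intermediate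
11 | but-2-yn-1-ol | CC#CCO | starting material
12 | sodium 2,2-bis(2-methoxyethoxy)-3-methyl-2,5-dihydro-1,2-oxaaluminol-2-uide (cyclic alkenylaluminate) | [Na+].CC1=CCO[Al-]1(OCCOC)OCCOC | intermediate
13 | (Z)-3-iodobut-2-en-1-ol | C/C(I)=C/CO | intermediate
14 | (Z)-1-bromo-3-iodobut-2-ene | C/C(I)=C/CBr | intermediate
15 | (Z)-6-iodohept-5-en-2-yne | CC#CC/C=C(/C)I | intermediate
16 | chlorobis(cyclopentadienyl)[(2E,5Z)-6-iodohepta-2,5-dien-2-yl]zirconium | C/C(=C\C/C=C(/C)I)[Zr](Cl)(C1C=CC=C1)C1C=CC=C1 | intermediate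
17 | dimethyl 2-[(3S,5S,6E,9Z)-1-[(2R,3R)-3-{2-[(tert-butyldimethylsilyl)oxy]ethyl}-2-methyloxiran-2-yl]-5-hydroxy-10-iodo-6-methylundeca-6,9-dien-3-yl]malonate | CC(C)(C)[Si](C)(C)OCC[C@H]1O[C@]1(C)CC[C@H](C(C(=O)OC)C(=O)OC)C[C@H](O)/C(C)=C/C/C=C(/C)I | intermediate
18 | 5-O-tert-butyldimethylsilyl ether of 17 | CC(C)(C)[Si](C)(C)OCC[C@H]1O[C@]1(C)CC[C@H](C(C(=O)OC)C(=O)OC)C[C@H](O[Si](C)(C)C(C)(C)C)/C(C)=C/C/C=C(/C)I | intermediate
19 | malonic acid corresponding to diester 18 | CC(C)(C)[Si](C)(C)OCC[C@H]1O[C@]1(C)CC[C@H](C(C(=O)O)C(=O)O)C[C@H](O[Si](C)(C)C(C)(C)C)/C(C)=C/C/C=C(/C)I | intermediate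
20 | 2-[(3S,5S,6E,9Z)-5-[(tert-butyldimethylsilyl)oxy]-1-[(2R,3R)-3-{2-[(tert-butyldimethylsilyl)oxy]ethyl}-2-methyloxiran-2-yl]-10-iodo-6-methylundeca-6,9-dien-3-yl]prop-2-enoic acid | CC(C)(C)[Si](C)(C)OCC[C@H]1O[C@]1(C)CC[C@H](C(=C)C(=O)O)C[C@H](O[Si](C)(C)C(C)(C)C)/C(C)=C/C/C=C(/C)I | intermediate
21 | (4S,7S)-7-[(1R)-3-[(tert-butyldimethylsilyl)oxy]-1-hydroxypropyl]-4-[(2S,3E,6Z)-2-[(tert-butyldimethylsilyl)oxy]-7-iodo-3-methylocta-3,6-dien-1-yl]-7-methyl-3-methylideneoxepan-2-one | C=C1C(=O)O[C@@]([C@H](O)CCO[Si](C)(C)C(C)(C)C)(C)CC[C@H]1C[C@H](O[Si](C)(C)C(C)(C)C)/C(C)=C/C/C=C(/C)I | intermediate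
22 | (4S,7S)-4-[(2S,3E,6Z)-2-[(tert-butyldimethylsilyl)oxy]-7-iodo-3-methylocta-3,6-dien-1-yl]-7-[(1R)-1,3-dihydroxypropyl]-7-methyl-3-methylideneoxepan-2-one | C=C1C(=O)O[C@@]([C@H](O)CCO)(C)CC[C@H]1C[C@H](O[Si](C)(C)C(C)(C)C)/C(C)=C/C/C=C(/C)I | intermediate
23 | (4S,7S)-4-[(2S,3E,6Z)-2-[(tert-butyldimethylsilyl)oxy]-7-iodo-3-methylocta-3,6-dien-1-yl]-7-[(1R)-1-hydroxy-3-oxopropyl]-7-methyl-3-methylideneoxepan-2-one | C=C1C(=O)O[C@@]([C@H](O)CC=O)(C)CC[C@H]1C[C@H](O[Si](C)(C)C(C)(C)C)/C(C)=C/C/C=C(/C)I | intermediate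
24 | (1S,3S,4E,7Z,9RS,11R,12S)-3-[(tert-butyldimethylsilyl)oxy]-9,11-dihydroxycembra-4,7,15(17)-trien-16,12-olide (C9 epimers) | C=C1C(=O)O[C@@]2(C)CC[C@H]1C[C@H](O[Si](C)(C)C(C)(C)C)/C(C)=C/C/C=C(/C)C(O)C[C@H]2O | intermediate
25 | (1S,3S,4E,7Z,11R,12S)-3-[(tert-butyldimethylsilyl)oxy]-11-hydroxy-9-oxocembra-4,7,15(17)-trien-16,12-olide | C=C1C(=O)O[C@@]2(C)CC[C@H]1C[C@H](O[Si](C)(C)C(C)(C)C)/C(C)=C/C/C=C(/C)C(=O)C[C@H]2O | intermediate
26 | (1S,3S,4E,7Z,9R,11R,12S)-11-acetoxy-3-[(tert-butyldimethylsilyl)oxy]-9-hydroxycembra-4,7,15(17)-trien-16,12-olide | C=C1C(=O)O[C@@]2(C)CC[C@H]1C[C@H](O[Si](C)(C)C(C)(C)C)/C(C)=C/C/C=C(/C)[C@H](O)C[C@H]2OC(C)=O | intermediate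
27 | (1S,3S,4E,7Z,9R,11R,12S)-11-acetoxy-3,9-dihydroxycembra-4,7,15(17)-trien-16,12-olide (CNP0183491.1) | C=C1C(=O)O[C@@]2(C)CC[C@H]1C[C@H](O)/C(C)=C/C/C=C(/C)[C@H](O)C[C@H]2OC(C)=O | target

**Step count and risks**

Total step count: 19. Longest linear sequence: 16 steps (1 to 27 through steps 1–5 and 9–19); steps 6–8 make the enyne 15 in a side branch.

The three steps most likely to fail:

Step 9 (the proposed new step). The Zr-to-Cr transfer may be slow, turnover may stall, or the enantioselectivity may be low. The fallback uses known chemistry, sets out from 10 and 15 and comes back at 17. Enyne 15 is hydrozirconated to 16 as before and transmetalated with ZnMe2 (toluene, −65 °C) to the methyl(alkenyl)zinc F1, used in threefold excess so that the malonate C–H is absorbed. Uncatalysed addition of F1 to aldehyde 10 at 0 °C gives the C3-epimeric allylic alcohols F2. Dess–Martin oxidation gives the enone F3, and reduction with (R)-Me-CBS oxazaborolidine and catecholborane (the 1-methylalkenyl group acting as the large substituent) gives 17.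

Step 13. The 7-exo opening may be slow, or the O9 silyl ether may compete for C12. The fallback sets out from 19 and comes back at 21. The ring is closed one step earlier from the more acidic malonic diacid 19, in which either carboxyl can attack C12 and the second acts as the internal acid (CH2Cl2, 0 °C, optionally with camphorsulfonic acid), to give the α-carboxy-ε-lactone F4 as C15 epimers. F4 is then methylenated with loss of CO2 ((CH2O)n, Et2NH, THF, 60 °C), the classical α-carboxy-lactone route to α-methylene lactones, to give 21.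

Step 16. The hindered Z-iodoalkene may be reduced or give oligomers instead of the 14-membered ring. The fallback sets out from 21 and comes back at 26; it forms the same C8–C9 bond as a ketone by an intramolecular Stille acylation. Alcohol 21 is acetylated (Ac2O, DMAP, pyridine) to the 11-acetate F5. The primary silyl group is removed (HF·pyridine, pyridine) to give the alcohol F6, which is oxidised (TEMPO, PhI(OAc)2, MeCN/H2O) to the iodo acid F7. Iodine is exchanged for tin (Pd(PPh3)4, Me3SnSnMe3, i-Pr2NEt) to give the stannyl acid F8. This is converted with 1-chloro-N,N,2-trimethylprop-1-enylamine into the acid chloride F9 (not isolated) and cyclised at high dilution (Pd2(dba)3, tri(2-furyl)phosphine, THF) to the macrocyclic 11-acetoxy-9-ketone F10. Reduction with (S)-Me-CBS oxazaborolidine and catecholborane at −78 °C then gives the (9R)-alcohol 26.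

Further compounds
F1 | step 9 | methyl[(2E,5Z)-6-iodohepta-2,5-dien-2-yl]zinc | C/C(=C\C/C=C(/C)I)[Zn]C
F2 | step 9 | dimethyl 2-[(3S,5RS,6E,9Z)-1-[(2R,3R)-3-{2-[(tert-butyldimethylsilyl)oxy]ethyl}-2-methyloxiran-2-yl]-5-hydroxy-10-iodo-6-methylundeca-6,9-dien-3-yl]malonate (C3 epimers of 17) | CC(C)(C)[Si](C)(C)OCC[C@H]1O[C@]1(C)CC[C@H](C(C(=O)OC)C(=O)OC)CC(O)/C(C)=C/C/C=C(/C)I
F3 | step 9 | dimethyl 2-[(3S,6E,9Z)-1-[(2R,3R)-3-{2-[(tert-butyldimethylsilyl)oxy]ethyl}-2-methyloxiran-2-yl]-10-iodo-6-methyl-5-oxoundeca-6,9-dien-3-yl]malonate | CC(C)(C)[Si](C)(C)OCC[C@H]1O[C@]1(C)CC[C@H](C(C(=O)OC)C(=O)OC)CC(=O)/C(C)=C/C/C=C(/C)I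
F4 | step 13 | (4S,7S)-7-[(1R)-3-[(tert-butyldimethylsilyl)oxy]-1-hydroxypropyl]-4-[(2S,3E,6Z)-2-[(tert-butyldimethylsilyl)oxy]-7-iodo-3-methylocta-3,6-dien-1-yl]-7-methyl-2-oxooxepane-3-carboxylic acid (C3 epimers) | OC(=O)C1C(=O)O[C@@]([C@H](O)CCO[Si](C)(C)C(C)(C)C)(C)CC[C@H]1C[C@H](O[Si](C)(C)C(C)(C)C)/C(C)=C/C/C=C(/C)I
F5 | step 16 | 11-O-acetate of 21 | C=C1C(=O)O[C@@]([C@H](OC(C)=O)CCO[Si](C)(C)C(C)(C)C)(C)CC[C@H]1C[C@H](O[Si](C)(C)C(C)(C)C)/C(C)=C/C/C=C(/C)I
F6 | step 16 | 11-O-acetate of 22 (primary C9 alcohol) | C=C1C(=O)O[C@@]([C@H](OC(C)=O)CCO)(C)CC[C@H]1C[C@H](O[Si](C)(C)C(C)(C)C)/C(C)=C/C/C=C(/C)I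
F7 | step 16 | (3R)-3-acetoxy-3-[(2S,5S)-5-[(2S,3E,6Z)-2-[(tert-butyldimethylsilyl)oxy]-7-iodo-3-methylocta-3,6-dien-1-yl]-2-methyl-6-methylidene-7-oxooxepan-2-yl]propanoic acid | C=C1C(=O)O[C@@]([C@H](OC(C)=O)CC(=O)O)(C)CC[C@H]1C[C@H](O[Si](C)(C)C(C)(C)C)/C(C)=C/C/C=C(/C)I
F8 | step 16 | trimethylstannyl analogue of F7 (SnMe3 in place of I, Z retained) | C=C1C(=O)O[C@@]([C@H](OC(C)=O)CC(=O)O)(C)CC[C@H]1C[C@H](O[Si](C)(C)C(C)(C)C)/C(C)=C/C/C=C(/C)[Sn](C)(C)C
F9 | step 16 | acid chloride of F8 | C=C1C(=O)O[C@@]([C@H](OC(C)=O)CC(=O)Cl)(C)CC[C@H]1C[C@H](O[Si](C)(C)C(C)(C)C)/C(C)=C/C/C=C(/C)[Sn](C)(C)C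
F10 | step 16 | (1S,3S,4E,7Z,11R,12S)-11-acetoxy-3-[(tert-butyldimethylsilyl)oxy]-9-oxocembra-4,7,15(17)-trien-16,12-olide | C=C1C(=O)O[C@@]2(C)CC[C@H]1C[C@H](O[Si](C)(C)C(C)(C)C)/C(C)=C/C/C=C(/C)C(=O)C[C@H]2OC(C)=O
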